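Sunday's first product fell from 12% to 3% in 2.33 h, a shorter span than the 5.00 h in which Monday's fell from 16% to 11%.

| flask | substrate | coupling partner | temperature | remark | time |
|---|---|---|---|---|---|
| Monday's | 0.067 M | 0.095 M | 60 °C | run made earlier |  |
| Sunday's | 0.15 M | 0.095 M | 82 °C | run made earlier |  |
| Thursday's | 0.10 M | 0.048 M | 60 °C | run made earlier |  |
| alder | 0.10 M | 0.0950 M | 70 °C |  | 6.0 h |
| oak | 0.10 M | 0.0950 M | 50 °C |  | 6.0 h |
| ash | 0.10 M | 0.0950 M |  | at 90 °C until 80 min, from then on at 50 °C | 6.0 h |
| larch | 0.10 M | 0.0950 M | 90 °C |  | 6.0 h |

| run | time / h | first product / % |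
|---|---|---|
| Monday's | 0.667 | 19 |
| Monday's | 1.33 | 20 |
| Monday's | 3.00 | 16 |
| Monday's | 8.00 | 11 |
| Sunday's | 0.667 | 12 |
| Sunday's | 1.33 | 6 |
| Sunday's | 2.00 | 5 |
| Sunday's | 3.00 | 3 |
| Thursday's | 1.00 | 13 |
| Thursday's | 2.50 | 17 |
| Thursday's | 5.00 | 15 |
| Thursday's | 8.00 | 14 |

(readings scatter by 1.5 percentage points)

1. which flask leads in amount of first product, in percent of the substrate charged ("all alike" within 1.5 percentage points) (alder / oak / ash / larch / all alike)
2. how much first product is there at the end, in percent of the substrate charged: alder
3. how much first product is there at the end, in percent of the substrate charged: oak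
4. how much first product is there at the end, in percent of the substrate charged: ash
5. how much first product is there at the end, in percent of the substrate charged: larch

- the numbers in the tables scatter by 1.5 percentage points (one standard deviation)

I read these tables as c(first product) in molar, that is, percent times the substrate charge. I took the slope of the reciprocal of c(first product) against time as the loss constant kL, an apparent second-order rate constant.

Monday's last two readings gave 0.141 M⁻¹ min⁻¹ at 60 °C. Sunday's first and last gave 1.19 M⁻¹ min⁻¹ at 82 °C. Their substrate charges differ too, but I put the change down to temperature, so kL doubled about every 7.16 K, a reading from two scattered slopes. Thursday's row, with 0.048 M of coupling partner and 0.10 M of substrate, gave 0.0382 M⁻¹ min⁻¹, lower than Monday's at the same temperature. I therefore kept to the two rows whose partner charge matches the four flasks.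

For a start I took Sunday's first reading, 0.0180 M, the highest level read. For oak at 50 °C, kL scaled to 0.0536 M⁻¹ min⁻¹, and the reciprocal of kL times that start was 17.3 h. I call this the holding time, the span in which c(first product) halves by this rule.

Oak's holding time was longer than its run of 6.0 h. Alder's was 2.49 h and larch's 21.5 min, both shorter than the run. Ash spent 80 min at 90 °C, longer than larch's holding time. So I put oak first, with 13.4% by c0/(1+t/h).

The forecast also named oak, but it gave oak 18%, starting from about 0.024 M against my 0.0180 M. It gave alder 6%, ash 4.5% and larch 1.3%, since the loss “fits second order in product”.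

Oak led with 21.1%, against 5.75% in alder, 4.86% in ash and 0.663% in larch, and the forecast held. My own 13.4% for oak lay below that result. In oak, first product, each step taken net, was made 1.78 times faster than it was used up at 1.47 h, and the ratio was 0.777 at 6.00 h. At oak's end level the holding time was 14.7 h, longer than the run.

    first product ⇌ isomer of the product (K = 1.70, k = 1.00 × 10⁻⁴ min⁻¹, Ea = 107 kJ mol⁻¹, ΔH = 0 kJ mol⁻¹)
    coupling partner + first product → bis adduct + by-product (k = 0.0920 M⁻¹ min⁻¹, Ea = 76.0 kJ mol⁻¹)
    first product + by-product → side product (k = 0.00770 M⁻¹ min⁻¹, Ea = 79.0 kJ mol⁻¹)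
    substrate + coupling partner → first product + by-product (k = 0.0420 M⁻¹ min⁻¹, Ea = 57.0 kJ mol⁻¹)
    (constants at 50 °C)

The neighbour, like oak but kept at 65 °C, had by my reckoning a holding time of 4.04 h, which gave 7.24%. The computed result for that flask was 9.38%.

(The data stem from a simulated flask from invented constants; noise was put on by code.)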